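**Retrosynthetic overview**

1. The target comes from its tetrakis(triisopropylsilyl) ether by one buffered fluoride step; all four phenols are carried as silyl ethers so that no Brønsted acid meets the 3-methylbut-3-enyl chain beside the ring B phenol.
2. Ring C is the only ring made and is closed last at C2–C3. The strategy rests on C2, which bears both O1 and the ring B aryl group: before closure it is the CH2 of an O1 benzyl ether, six atoms (C3, C4, C4a, C8a, O1, C2) from a carbenoid at C3, and a chiral dirhodium carboxylate inserts that carbenoid and sets C2.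
3. The diazoketone comes from the aryl methyl ketone by detrifluoroacetylative diazo transfer; the ketone comes from Mitsunobu etherification (O1–CH2) of the ring A phenol with the ring B benzyl alcohol.
4. The ring A phenol comes from phloroacetophenone: the C8 oxygen is a formyl group (Vilsmeier–Haack) turned into OH (Baeyer–Villiger/Dakin), and the hydroxyl between the two carbonyls, the later O1, is never protected.
5. The ring B alcohol comes from 3-bromo-4-hydroxybenzaldehyde by silylation, Negishi coupling with the zinc reagent of 4-bromo-2-methylbut-1-ene, and reduction; rings A and B are in the starting materials.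

Key step: step 10

Assumption: one enantiomer of Rh2(PTTL)4 is taken to give the 2S product in this 1,6-insertion; that enantiomer is chosen by trial.

**Route**

Step 1
Reactants: 1 2',4',6'-trihydroxyacetophenone (dried)
Product: 3 3-acetyl-2,4,6-trihydroxybenzaldehyde, via iminium chloride 2 (not isolated)
Conditions: POCl3 (1.1 equiv), DMF, EtOAc, 0 °C to rt; then H2O, 50 °C
Reagents that add atoms: N,N-dimethylformamide, CN(C)C=O (formyl carbon); water, O (carbonyl oxygen)
Why: Vilsmeier–Haack formylation, in which the chloroiminium ion attacks one of the two equivalent, strongly activated ring positions, the new acyl group deactivates the ring against a second formylation, and hydrolysis of 2 gives the aldehyde.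

Step 2
Reactants: 3 3-acetyl-2,4,6-trihydroxybenzaldehyde
Product: 4 3-acetyl-2-hydroxy-4,6-bis(triisopropylsilyloxy)benzaldehyde
Conditions: TIPSCl (2.3 equiv), imidazole, DMAP (cat.), DMF, rt to 40 °C
Reagents that add atoms: triisopropylsilyl chloride, CC(C)[Si](Cl)(C(C)C)C(C)C
Why: Silyl ether formation, which should stop at the bis-ether because the hydroxyl between the two carbonyl groups is flanked on both sides and hydrogen-bonded, whereas the other two each have a free neighbouring position.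

Step 3
Reactants: 4 3-acetyl-2-hydroxy-4,6-bis(triisopropylsilyloxy)benzaldehyde
Product: 6 1-[2,3-dihydroxy-4,6-bis(triisopropylsilyloxy)phenyl]ethanone, via aryl formate 5 (not isolated)
Conditions: mCPBA (1.1 equiv), NaHCO3, CH2Cl2, 0 °C; then MeOH, NaHCO3, 0 °C
Reagents that add atoms: 3-chloroperbenzoic acid, OOC(=O)c1cccc(Cl)c1 (one oxygen)
Why: Baeyer–Villiger (Dakin-type) oxidation, in which the electron-rich aryl group migrates in the Criegee adduct of the aldehyde, the hindered aryl methyl ketone reacts far more slowly, and mild methanolysis of formate 5 frees the hydroxyl at the future C8.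

Step 4
Reactants: 6 1-[2,3-dihydroxy-4,6-bis(triisopropylsilyloxy)phenyl]ethanone
Product: 7 1-[2-hydroxy-3,4,6-tris(triisopropylsilyloxy)phenyl]ethanone
Conditions: TIPSOTf (1.1 equiv), 2,6-lutidine, CH2Cl2, −40 to 0 °C
Reagents that add atoms: triisopropylsilyl trifluoromethanesulfonate, CC(C)[Si](OS(=O)(=O)C(F)(F)F)(C(C)C)C(C)C
Why: Silylation of the non-chelated catechol hydroxyl, with the other hydroxyl held in a hydrogen bond to the acetyl group and flanked on both sides; a silyl shift between the vicinal oxygens beforehand would lead to the same tris-silyl ether.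

Step 5
Reactants: 8 3-bromo-4-hydroxybenzaldehyde
Product: 9 3-bromo-4-(triisopropylsilyloxy)benzaldehyde
Conditions: TIPSCl, imidazole, DMF, rt
Reagents that add atoms: triisopropylsilyl chloride, CC(C)[Si](Cl)(C(C)C)C(C)C
Why: Standard silyl ether formation at the only hydroxyl, which masks the acidic phenol for the organozinc coupling.

Step 6
Reactants: 9 3-bromo-4-(triisopropylsilyloxy)benzaldehyde; 10 4-bromo-2-methylbut-1-ene
Product: 12 3-(3-methylbut-3-en-1-yl)-4-(triisopropylsilyloxy)benzaldehyde, via homoallylzinc bromide 11 (not isolated)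
Conditions: 10, Zn dust (activated by BrCH2CH2Br and Me3SiCl), LiCl, THF, 40 °C; then 9, Pd(OAc)2 (2 mol%), SPhos (2-dicyclohexylphosphino-2',6'-dimethoxybiphenyl, 4 mol%), THF, rt to 45 °C
Reagents that add atoms: none
Why: Negishi sp2–sp3 cross-coupling, in which the alkylzinc halide leaves the aldehyde untouched and the bulky biaryl phosphine makes reductive elimination faster than β-hydride elimination at the bromide beside the silyloxy group.

Step 7
Reactants: 12 3-(3-methylbut-3-en-1-yl)-4-(triisopropylsilyloxy)benzaldehyde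
Product: 13 [3-(3-methylbut-3-en-1-yl)-4-(triisopropylsilyloxy)phenyl]methanol
Conditions: NaBH4, MeOH–THF, 0 °C
Reagents that add atoms: none
Why: Borohydride reduction of the aldehyde, which leaves the isolated alkene and the aryl silyl ether untouched at low temperature.

Step 8
Reactants: 7 1-[2-hydroxy-3,4,6-tris(triisopropylsilyloxy)phenyl]ethanone; 13 [3-(3-methylbut-3-en-1-yl)-4-(triisopropylsilyloxy)phenyl]methanol
Product: 14 1-[2-{[3-(3-methylbut-3-en-1-yl)-4-(triisopropylsilyloxy)phenyl]methoxy}-3,4,6-tris(triisopropylsilyloxy)phenyl]ethanone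
Conditions: PPh3, DIAD, THF (0.2 M), 0 °C to rt
Reagents that add atoms: none
Why: Mitsunobu etherification, in which the acidic ortho-acyl phenol (the only free hydroxyl of 7) displaces the alkoxyphosphonium ion of the primary, electron-rich benzyl alcohol under neutral conditions that spare the aryl silyl ethers.

Step 9
Reactants: 14 1-[2-{[3-(3-methylbut-3-en-1-yl)-4-(triisopropylsilyloxy)phenyl]methoxy}-3,4,6-tris(triisopropylsilyloxy)phenyl]ethanone
Product: 16 2-diazo-1-[2-{[3-(3-methylbut-3-en-1-yl)-4-(triisopropylsilyloxy)phenyl]methoxy}-3,4,6-tris(triisopropylsilyloxy)phenyl]ethanone, via trifluoroacetyl ketone 15 (not isolated)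
Conditions: LiN(SiMe3)2 (1.1 equiv), THF, −78 °C; CF3CO2CH2CF3, −78 °C; then 4-acetamidobenzenesulfonyl azide, Et3N, H2O (1 equiv), MeCN, rt
Reagents that add atoms: 4-acetamidobenzenesulfonyl azide, CC(=O)Nc1ccc(cc1)S(=O)(=O)N=[N+]=[N-] (the two diazo nitrogens); 2,2,2-trifluoroethyl trifluoroacetate, FC(F)(F)COC(=O)C(F)(F)F (trifluoroacetyl group of 15 only, lost again)
Why: Detrifluoroacetylative diazo transfer (Danheiser), in which the kinetic lithium enolate of the methyl ketone is trifluoroacetylated to the activated 1,3-diketone 15 and the sulfonyl azide then transfers N2 with loss of the trifluoroacetyl group as its sulfonamide.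

Step 10
Reactants: 16 2-diazo-1-[2-{[3-(3-methylbut-3-en-1-yl)-4-(triisopropylsilyloxy)phenyl]methoxy}-3,4,6-tris(triisopropylsilyloxy)phenyl]ethanone
Product: 17 (2S)-2-[3-(3-methylbut-3-en-1-yl)-4-(triisopropylsilyloxy)phenyl]-5,7,8-tris(triisopropylsilyloxy)chroman-4-one
Conditions: Rh2(PTTL)4, dirhodium tetrakis[N-phthaloyl-tert-leucinate] (2 mol%, enantiomer chosen for the 2S configuration of 17), CH2Cl2, 4 Å molecular sieves, slow addition of 16 by syringe pump, 0 °C to rt
Reagents that add atoms: none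
Why: Loss of N2 from 16 on the dirhodium tetracarboxylate gives an electrophilic rhodium carbenoid at C3, which inserts into one of the two enantiotopic C–H bonds of the O1–CH2–aryl group through a three-centre, hydride-transfer-like transition state and so forms C2–C3. The closest known reaction type is the dirhodium-catalysed enantioselective intramolecular C–H insertion of 2-alkoxyphenyl diazoketones to 2-substituted chroman-4-ones. Ring C closes as a six-membered ring by 1,6-insertion (C3, C4, C4a, C8a, O1, C2). The C2 stereocentre is under catalyst control: the chiral N-phthaloyl-tert-leucinate ligands around the carbenoid tell the two benzylic hydrogens apart, and the substrate has no other stereocentre. The step needs site selectivity and chemoselectivity over oxonium ylide formation at O1 followed by a Stevens benzyl shift; the C2–H bonds are doubly activated (ether oxygen and para-silyloxyaryl group), every other oxygen carries a silyl group with no O–C–H bond, and O1 is a weakly basic aryl ether oxygen shielded by the C8 silyloxy group. Slow addition at high dilution should suppress carbene dimerisation and intermolecular cyclopropanation of the remote 1,1-disubstituted alkene.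

Step 11
Reactants: 17 (2S)-2-[3-(3-methylbut-3-en-1-yl)-4-(triisopropylsilyloxy)phenyl]-5,7,8-tris(triisopropylsilyloxy)chroman-4-one
Product: 18 (2S)-5,7,8-trihydroxy-2-[4-hydroxy-3-(3-methylbut-3-en-1-yl)phenyl]-2,3-dihydro-4H-chromen-4-one
Conditions: Bu4NF–AcOH (1:1, 5 equiv), THF, degassed, argon, 0 °C to rt
Reagents that add atoms: none
Why: Fluoride-induced cleavage of the four aryl silyl ethers, with acetic acid keeping the freed phenols protonated so that ring opening at O1–C2 (racemisation through the chalcone or quinone methide) and air oxidation of the 5,7,8-trihydroxy ring should not set in, and with no acid strong enough to protonate the 1,1-disubstituted alkene.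

**Compound list**

1 | 2',4',6'-trihydroxyacetophenone | CC(=O)c1c(O)cc(O)cc1O | starting material
2 | [(3-acetyl-2,4,6-trihydroxyphenyl)methylidene]dimethylammonium chloride | CC(=O)c1c(O)cc(O)c(C=[N+](C)C)c1O.[Cl-] | intermediate
3 | 3-acetyl-2,4,6-trihydroxybenzaldehyde | CC(=O)c1c(O)cc(O)c(C=O)c1O | intermediate
4 | 3-acetyl-2-hydroxy-4,6-bis(triisopropylsilyloxy)benzaldehyde | CC(=O)c1c(O[Si](C(C)C)(C(C)C)C(C)C)cc(O[Si](C(C)C)(C(C)C)C(C)C)c(C=O)c1O | intermediate
5 | 3-acetyl-2-hydroxy-4,6-bis(triisopropylsilyloxy)phenyl formate | CC(=O)c1c(O[Si](C(C)C)(C(C)C)C(C)C)cc(O[Si](C(C)C)(C(C)C)C(C)C)c(OC=O)c1O | intermediate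
6 | 1-[2,3-dihydroxy-4,6-bis(triisopropylsilyloxy)phenyl]ethanone | CC(=O)c1c(O[Si](C(C)C)(C(C)C)C(C)C)cc(O[Si](C(C)C)(C(C)C)C(C)C)c(O)c1O | intermediate
7 | 1-[2-hydroxy-3,4,6-tris(triisopropylsilyloxy)phenyl]ethanone | CC(=O)c1c(O[Si](C(C)C)(C(C)C)C(C)C)cc(O[Si](C(C)C)(C(C)C)C(C)C)c(O[Si](C(C)C)(C(C)C)C(C)C)c1O | intermediate
8 | 3-bromo-4-hydroxybenzaldehyde | O=Cc1ccc(O)c(Br)c1 | starting material
9 | 3-bromo-4-(triisopropylsilyloxy)benzaldehyde | O=Cc1ccc(O[Si](C(C)C)(C(C)C)C(C)C)c(Br)c1 | intermediate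
10 | 4-bromo-2-methylbut-1-ene | C=C(C)CCBr | starting material
11 | (3-methylbut-3-en-1-yl)zinc bromide | C=C(C)CC[Zn]Br | intermediate
12 | 3-(3-methylbut-3-en-1-yl)-4-(triisopropylsilyloxy)benzaldehyde | O=Cc1ccc(O[Si](C(C)C)(C(C)C)C(C)C)c(CCC(C)=C)c1 | intermediate
13 | [3-(3-methylbut-3-en-1-yl)-4-(triisopropylsilyloxy)phenyl]methanol | OCc1ccc(O[Si](C(C)C)(C(C)C)C(C)C)c(CCC(C)=C)c1 | intermediate
14 | 1-[2-{[3-(3-methylbut-3-en-1-yl)-4-(triisopropylsilyloxy)phenyl]methoxy}-3,4,6-tris(triisopropylsilyloxy)phenyl]ethanone | CC(=O)c1c(O[Si](C(C)C)(C(C)C)C(C)C)cc(O[Si](C(C)C)(C(C)C)C(C)C)c(O[Si](C(C)C)(C(C)C)C(C)C)c1OCc1ccc(O[Si](C(C)C)(C(C)C)C(C)C)c(CCC(C)=C)c1 | intermediate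
15 | 4,4,4-trifluoro-1-[2-{[3-(3-methylbut-3-en-1-yl)-4-(triisopropylsilyloxy)phenyl]methoxy}-3,4,6-tris(triisopropylsilyloxy)phenyl]butane-1,3-dione | O=C(CC(=O)C(F)(F)F)c1c(O[Si](C(C)C)(C(C)C)C(C)C)cc(O[Si](C(C)C)(C(C)C)C(C)C)c(O[Si](C(C)C)(C(C)C)C(C)C)c1OCc1ccc(O[Si](C(C)C)(C(C)C)C(C)C)c(CCC(C)=C)c1 | intermediate
16 | 2-diazo-1-[2-{[3-(3-methylbut-3-en-1-yl)-4-(triisopropylsilyloxy)phenyl]methoxy}-3,4,6-tris(triisopropylsilyloxy)phenyl]ethanone | [N-]=[N+]=CC(=O)c1c(O[Si](C(C)C)(C(C)C)C(C)C)cc(O[Si](C(C)C)(C(C)C)C(C)C)c(O[Si](C(C)C)(C(C)C)C(C)C)c1OCc1ccc(O[Si](C(C)C)(C(C)C)C(C)C)c(CCC(C)=C)c1 | intermediate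
17 | (2S)-2-[3-(3-methylbut-3-en-1-yl)-4-(triisopropylsilyloxy)phenyl]-5,7,8-tris(triisopropylsilyloxy)chroman-4-one | C=C(C)CCc1cc([C@@H]2CC(=O)c3c(O[Si](C(C)C)(C(C)C)C(C)C)cc(O[Si](C(C)C)(C(C)C)C(C)C)c(O[Si](C(C)C)(C(C)C)C(C)C)c3O2)ccc1O[Si](C(C)C)(C(C)C)C(C)C | intermediate
18 | (2S)-5,7,8-trihydroxy-2-[4-hydroxy-3-(3-methylbut-3-en-1-yl)phenyl]-2,3-dihydro-4H-chromen-4-one | C=C(C)CCc1cc([C@@H]2CC(=O)c3c(O)cc(O)c(O)c3O2)ccc1O | target

**Step count and risks**

Total step count: 11. Longest linear sequence: 8 steps (steps 1–4 and 8–11).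

Steps most likely to fail:

Step 10. The carbenoid may add to O1 instead of inserting, and the oxonium ylide would then shift the benzyl group to give a benzofuranone; the enantiotopic hydrogens may also be told apart only poorly. The fallback sets out from 7 and 12 and forms C2–C3 first. Aldol addition of the dianion of 7 (LiN(SiMe3)2, 2.2 equiv, THF, −78 °C) to aldehyde 12 should give racemic 3-hydroxy-1-[2-hydroxy-3,4,6-tris(triisopropylsilyloxy)phenyl]-3-[3-(3-methylbut-3-en-1-yl)-4-(triisopropylsilyloxy)phenyl]propan-1-one F1. Mitsunobu cyclodehydration (PPh3, DIAD, THF) then closes O1–C2 to the racemic 2-[3-(3-methylbut-3-en-1-yl)-4-(triisopropylsilyloxy)phenyl]-5,7,8-tris(triisopropylsilyloxy)chroman-4-one F2. Preparative HPLC on a chiral stationary phase removes the (2R)-enantiomer F3 and the route is rejoined at 17.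

Step 8. The phenol is hydrogen-bonded and flanked by the acetyl and a silyloxy group, so capture of the alkoxyphosphonium ion may be slow and alkylation of the reduced azodicarboxylate may take over. The fallback sets out from 13: an Appel reaction (CBr4, PPh3, CH2Cl2, 0 °C) should give 4-(bromomethyl)-2-(3-methylbut-3-en-1-yl)-1-(triisopropylsilyloxy)benzene F4, which alkylates 7 in a Williamson etherification (K2CO3, acetone, 50 °C) and rejoins the route at 14.

Step 3. The peracid may oxidise the electron-rich catechol further, and the silyl ethers on the acidic, carbonyl-conjugated phenols of 4 (made in steps 1 and 2) may be lost during oxidation or methanolysis. The fallback sets out from 1 and replaces steps 1–4 by para-hydroxylation.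
- Benzylation (BnBr, 2.1 equiv, K2CO3, acetone) should give 1-[2,4-bis(benzyloxy)-6-hydroxyphenyl]ethanone F5.
- Elbs persulfate oxidation (K2S2O8, aqueous NaOH–pyridine, rt) oxidises para to the free hydroxyl via potassium 3-acetyl-2,6-bis(benzyloxy)-4-hydroxyphenyl sulfate F6, which hot dilute HCl hydrolyses to 1-[2,4-bis(benzyloxy)-3,6-dihydroxyphenyl]ethanone F7.
- Silylation of both hydroxyls (TIPSOTf, 2,6-lutidine) gives 1-[2,4-bis(benzyloxy)-3,6-bis(triisopropylsilyloxy)phenyl]ethanone F8.
- Hydrogenolysis (H2, Pd on carbon, EtOAc) gives 1-[2,4-dihydroxy-3,6-bis(triisopropylsilyloxy)phenyl]ethanone F9.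
- Silylation of the non-chelated para hydroxyl (TIPSCl, imidazole) rejoins the route at 7.

**Further compounds**

F1 | step 10 | 3-hydroxy-1-[2-hydroxy-3,4,6-tris(triisopropylsilyloxy)phenyl]-3-[3-(3-methylbut-3-en-1-yl)-4-(triisopropylsilyloxy)phenyl]propan-1-one (racemic) | C=C(C)CCc1cc(C(O)CC(=O)c2c(O)c(O[Si](C(C)C)(C(C)C)C(C)C)c(O[Si](C(C)C)(C(C)C)C(C)C)cc2O[Si](C(C)C)(C(C)C)C(C)C)ccc1O[Si](C(C)C)(C(C)C)C(C)C
F2 | step 10 | 2-[3-(3-methylbut-3-en-1-yl)-4-(triisopropylsilyloxy)phenyl]-5,7,8-tris(triisopropylsilyloxy)chroman-4-one (racemic) | C=C(C)CCc1cc(C2CC(=O)c3c(O[Si](C(C)C)(C(C)C)C(C)C)cc(O[Si](C(C)C)(C(C)C)C(C)C)c(O[Si](C(C)C)(C(C)C)C(C)C)c3O2)ccc1O[Si](C(C)C)(C(C)C)C(C)C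
F3 | step 10 | (2R)-2-[3-(3-methylbut-3-en-1-yl)-4-(triisopropylsilyloxy)phenyl]-5,7,8-tris(triisopropylsilyloxy)chroman-4-one | C=C(C)CCc1cc([C@H]2CC(=O)c3c(O[Si](C(C)C)(C(C)C)C(C)C)cc(O[Si](C(C)C)(C(C)C)C(C)C)c(O[Si](C(C)C)(C(C)C)C(C)C)c3O2)ccc1O[Si](C(C)C)(C(C)C)C(C)C
F4 | step 8 | 4-(bromomethyl)-2-(3-methylbut-3-en-1-yl)-1-(triisopropylsilyloxy)benzene | BrCc1ccc(O[Si](C(C)C)(C(C)C)C(C)C)c(CCC(C)=C)c1
F5 | step 3 | 1-[2,4-bis(benzyloxy)-6-hydroxyphenyl]ethanone | CC(=O)c1c(O)cc(OCc2ccccc2)cc1OCc1ccccc1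
F6 | step 3 | potassium 3-acetyl-2,6-bis(benzyloxy)-4-hydroxyphenyl sulfate | CC(=O)c1c(O)cc(OCc2ccccc2)c(OS(=O)(=O)[O-])c1OCc1ccccc1.[K+]
F7 | step 3 | 1-[2,4-bis(benzyloxy)-3,6-dihydroxyphenyl]ethanone | CC(=O)c1c(O)cc(OCc2ccccc2)c(O)c1OCc1ccccc1
F8 | step 3 | 1-[2,4-bis(benzyloxy)-3,6-bis(triisopropylsilyloxy)phenyl]ethanone | CC(=O)c1c(O[Si](C(C)C)(C(C)C)C(C)C)cc(OCc2ccccc2)c(O[Si](C(C)C)(C(C)C)C(C)C)c1OCc1ccccc1
F9 | step 3 | 1-[2,4-dihydroxy-3,6-bis(triisopropylsilyloxy)phenyl]ethanone | CC(=O)c1c(O[Si](C(C)C)(C(C)C)C(C)C)cc(O)c(O[Si](C(C)C)(C(C)C)C(C)C)c1O
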